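Plan
- Labels: the upper unit has rings A (benzo), B (catechol) and C (pyran); the lower unit has rings D, E and F in the same sense. α means below and β above the plane in the usual flavan drawing (ring A left, O1 on top).
- Cuts: first the seven O-benzyl bonds and the upper C3–O bond, which is traced back to C3–B. Then O1–C2 and C3–C4 of ring C. Last, the bond from the future C4 to C6 of ring D.
- Enabling feature: upper C4 hangs on C4a, ortho to the O1-bearing C8a of ring A, and carries ring D. O1–C8a–C4a–C4 is therefore the oxadiene of an o-quinone methide, and C2=C3 with ring B is an (E)-styrene.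
- Forward: rings D, E and F come intact from (+)-taxifolin by 5-deoxygenation, C4 reduction and C6 bromination. Ring A is joined by aryllithium addition to a salicylaldehyde, and ring C closes last in the [4+2] step, which also brings in ring B.
- Stereochemistry: lower C2 and C3 come from the chiral pool. Upper C2, C3 and C4 arise together in the cycloaddition (relative: (E)-alkene, (E)-methide, endo; absolute: chiral Brønsted acid). Boron at C3 becomes hydroxyl with retention.

Key step: step 11

Assumption: the acid is taken as whichever enantiomer leaves open the methide face that leads to the 4α-aryl series. The two enantiomers are equally available.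

Step 1
Reactants: 1 (+)-taxifolin
Product: 2 (2R,3R)-7-benzyloxy-2-[3,4-bis(benzyloxy)phenyl]-3,5-dihydroxychroman-4-one
Conditions: BnBr (3.2 equiv), K2CO3, DMF, rt, argon
Reagents that add atoms: benzyl bromide, BrCc1ccccc1
Why: Williamson ether synthesis: carbonate ionises the 7-, 3′- and 4′-phenols, whereas the 5-hydroxyl is tied up in a hydrogen bond to the C4 carbonyl and the aliphatic 3-hydroxyl is not ionised, so three benzyl groups go on selectively and C2/C3 keep their configuration at room temperature.

Step 2
Reactants: 2 (2R,3R)-7-benzyloxy-2-[3,4-bis(benzyloxy)phenyl]-3,5-dihydroxychroman-4-one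
Product: 3 (2R,3R)-7-benzyloxy-2-[3,4-bis(benzyloxy)phenyl]-3-hydroxy-4-oxochroman-5-yl trifluoromethanesulfonate
Conditions: PhNTf2, Et3N, DMAP (cat.), CH2Cl2, 0 °C → rt
Reagents that add atoms: N-phenylbis(trifluoromethanesulfonimide), FC(F)(F)S(=O)(=O)N(c1ccccc1)S(=O)(=O)C(F)(F)F
Why: O-sulfonylation of a phenol with an N-aryl triflimide: this mild triflyl donor reacts only with the phenoxide that the amine generates from the acidic 5-hydroxyl and leaves the neutral secondary 3-hydroxyl alone.

Step 3
Reactants: 3 (2R,3R)-7-benzyloxy-2-[3,4-bis(benzyloxy)phenyl]-3-hydroxy-4-oxochroman-5-yl trifluoromethanesulfonate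
Product: 4 (2R,3R)-7-benzyloxy-2-[3,4-bis(benzyloxy)phenyl]-3-hydroxychroman-4-one (tri-O-benzylfustin)
Conditions: Pd(OAc)2 (5 mol %), Ph2P(CH2)3PPh2, HCO2H, Et3N, DMF, 60 °C, argon
Reagents that add atoms: none
Why: Palladium-catalysed hydrodeoxygenation of an aryl triflate with formate as hydride source: zerovalent palladium inserts into the C5–O bond, which the ortho carbonyl activates, bound formate loses CO2, and reductive elimination gives C5–H while the homogeneous catalyst spares the benzyl ethers.

Step 4
Reactants: 4 tri-O-benzylfustin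
Product: 5 (2R,3S,4R)-7-benzyloxy-2-[3,4-bis(benzyloxy)phenyl]chroman-3,4-diol
Conditions: NaBH4, THF/EtOH, 0 °C
Reagents that add atoms: none
Why: Borohydride reduction of an aryl ketone: axial hydride delivery to the half-chair should give mainly the all-equatorial 3,4-trans diol, and the C4 configuration is of no consequence because this centre is removed in step 5.

Step 5
Reactants: 5 (2R,3S,4R)-7-benzyloxy-2-[3,4-bis(benzyloxy)phenyl]chroman-3,4-diol
Product: 6 (2R,3S)-7-benzyloxy-2-[3,4-bis(benzyloxy)phenyl]chroman-3-ol (tri-O-benzylfisetinidol)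
Conditions: Et3SiH (5 equiv), TFA, CH2Cl2, −20 → 0 °C
Reagents that add atoms: none
Why: Ionic hydrogenation of a benzylic alcohol: acid ionises only the 4-hydroxyl, whose cation is stabilised by the para 7-benzyloxy group and the ortho ring oxygen, and excess silane should deliver hydride faster than a second benzo ring can attack, with C2 and C3 untouched.

Step 6
Reactants: 6 tri-O-benzylfisetinidol
Product: 7 (2R,3S)-3,7-bis(benzyloxy)-2-[3,4-bis(benzyloxy)phenyl]chroman (tetra-O-benzylfisetinidol)
Conditions: NaH, BnBr, DMF, 0 °C → rt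
Reagents that add atoms: benzyl bromide, BrCc1ccccc1
Why: Williamson ether synthesis on the sodium alkoxide of the only remaining hydroxyl, the flavan no longer containing a base-sensitive carbonyl.

Step 7
Reactants: 7 tetra-O-benzylfisetinidol
Product: 8 (2R,3S)-3,7-bis(benzyloxy)-2-[3,4-bis(benzyloxy)phenyl]-6-bromochroman
Conditions: NBS (1.0 equiv), CH2Cl2, −78 → 0 °C, dark
Reagents that add atoms: N-bromosuccinimide, O=C1CCC(=O)N1Br
Why: Electrophilic aromatic bromination: C6 of ring D is para to O1 and ortho to the 7-benzyloxy group and is less crowded than C8 between two oxygens (compare the 4-bromination of 1,3-dialkoxybenzenes), while the catechol-type ring E is much less activated.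

Step 8
Reactants: 9 2,4-dihydroxybenzaldehyde
Product: 10 4-(benzyloxy)-2-hydroxybenzaldehyde
Conditions: BnBr (1.0 equiv), NaHCO3, MeCN, reflux
Reagents that add atoms: benzyl bromide, BrCc1ccccc1
Why: Regioselective Williamson ether synthesis: the weak base ionises only the 4-hydroxyl, the 2-hydroxyl being hydrogen-bonded to the formyl group.

Step 9
Reactants: 8 (2R,3S)-3,7-bis(benzyloxy)-2-[3,4-bis(benzyloxy)phenyl]-6-bromochroman; 10 4-(benzyloxy)-2-hydroxybenzaldehyde
Product: 13 (4-benzyloxy-2-hydroxyphenyl){(2R,3S)-3,7-bis(benzyloxy)-2-[3,4-bis(benzyloxy)phenyl]chroman-6-yl}methanol (both carbinol epimers), via aryllithium 11 (not isolated), via sodium phenolate 12 (not isolated)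
Conditions: 8, n-BuLi, THF, −78 °C; separately 10, NaH, THF, 0 °C; combine at −78 °C, → −20 °C; aq NH4Cl
Reagents that add atoms: none
Why: Bromine–lithium exchange followed by 1,2-addition of the aryllithium to an aldehyde: the phenol is masked beforehand as its sodium salt so that no organolithium is spent as a base (addition to a metal phenolate is what takes place whenever excess aryl-metal reagent meets a free salicylaldehyde), and the new carbinol centre, formed without control, is erased in step 11.

Step 10
Reactants: 14 3,4-bis(benzyloxy)benzaldehyde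
Product: 15 (E)-2-{2-[3,4-bis(benzyloxy)phenyl]ethenyl}-4,4,5,5-tetramethyl-1,3,2-dioxaborolane
Conditions: CH2(Bpin)2, lithium 2,2,6,6-tetramethylpiperidide (from the amine and n-BuLi), THF, 0 °C; then 14, −78 °C → rt; H2O
Reagents that add atoms: bis(pinacolboryl)methane, CC1(C)OB(CB2OC(C)(C)C(C)(C)O2)OC1(C)C
Why: Boron–Wittig olefination: the α-boryl carbanion adds to the aldehyde and syn elimination of the boron–oxygen pair from the less crowded adduct gives the (E)-alkenylboronate.

Step 11
Reactants: 13 benzhydrol (both carbinol epimers); 15 (E)-styrylboronate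
Product: 17 hepta-O-benzyl-3-deoxy-3β-(pinacolboryl) derivative of the target (upper ring C: 2α-aryl/3β-boryl/4α-aryl; 2,3-trans-3,4-trans; 2,4-cis), via o-quinone methide 16 (not isolated)
Conditions: 3,3′-bis(2,4,6-triisopropylphenyl)-1,1′-binaphthyl-2,2′-diyl N-triflylphosphoramide (10 mol %, as the enantiomer that leads to 17), 15 (2.5 equiv), 4 Å MS, toluene, −20 → 0 °C, slow addition of 13
Reagents that add atoms: none
Why: Proposed new method: the strong chiral acid dehydrates 13 to the (E)-o-quinone methide 16 (ring D turned away from the carbonyl oxygen, positive character shared by the 7-benzyloxy group of ring A and the 2,4-dioxygenated ring D) and stays on its oxygen as a contact ion pair; the boron-bearing alkene carbon of 15 is the nucleophilic terminus because charge then builds up on the carbon conjugated with the 4′-benzyloxy group and hyperconjugated with the C–B bond, so it attacks C4 and the ring A oxygen collapses on that benzylic carbon. The closest known reaction type is the chiral phosphoric acid or N-triflylphosphoramide-catalysed [4+2] cycloaddition of o-quinone methides, made in situ from o-hydroxybenzhydrols, with styrenes and (E)-β-alkylstyrenes, which gives 2,4-cis-2,3-trans-chromans; a β-borylstyrene has not served as the two-carbon partner, and the stronger acid is chosen because 15 offers no hydrogen-bond donor, so only the electrophile can be activated. Ring C closes as a six-membered ring in a concerted but asynchronous inverse-demand oxa-[4+2] mode, C3–C4 forming ahead of O1–C2. C4 is set by the acid, whose 3,3′-aryl groups leave one methide face open (the lower-unit centres are too remote to steer but turn a facial error into a separable diastereomer); C2 is set relative to C4 by endo approach of ring B (2,4-cis) and C3 by suprafacial addition to the (E)-alkene (2,3-trans, 3,4-trans), so all three substituents end up equatorial and the kinetic product is also the most stable one. The step needs regioselectivity (secured by electron-rich ring B, whereas an enol ether would put its oxygen on C2), retention of boron against ipso-substitution and protodeboronation (secured by the weakly Lewis acidic, slowly exchanging pinacol ester, by the sieves and by the closeness of O1 to the developing cation) and suppression of Friedel–Crafts oligomerisation (all other phenols are benzylated and 13 meets an excess of 15).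

Step 12
Reactants: 17 3β-boryl dimer
Product: 18 hepta-O-benzyl derivative of the target with free upper 3β-hydroxyl
Conditions: NaBO3·4H2O, THF/H2O, rt
Reagents that add atoms: sodium perborate (NaBO3·4H2O, drawn as the anhydrous dimeric salt), O[B-]1(O)OO[B-](O)(O)OO1.[Na+].[Na+]
Why: Oxidation of a secondary alkylboronic ester: in the peroxo ate complex C3 shifts from boron to oxygen with retention, giving the 3β-hydroxyl, and this shift should outrun β-elimination of the ring oxygen, as it does in the oxidation stage of flav-3-ene hydroboration.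

Step 13
Reactants: 18 hepta-O-benzyl dimer
Product: 19 target, upper unit (2R,3S,4R), lower unit (2R,3S) (CNP0187520.3)
Conditions: H2 (1 atm), Pd(OH)2/C, THF/MeOH, rt
Reagents that add atoms: none
Why: Catalytic hydrogenolysis of all seven benzyl ethers under one atmosphere of hydrogen, conditions under which the cyclic C2–O1 ethers, the C4–C6 interflavan bond and the five stereocentres of benzylated flavan-3-ol oligomers persist.

Compound list
1 | (+)-taxifolin, (2R,3R)-2-(3,4-dihydroxyphenyl)-3,5,7-trihydroxychroman-4-one | Oc1cc(O)c2c(c1)O[C@H](c1ccc(O)c(O)c1)[C@@H](O)C2=O | starting material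
2 | (2R,3R)-7-benzyloxy-2-[3,4-bis(benzyloxy)phenyl]-3,5-dihydroxychroman-4-one | O(Cc1ccccc1)c1cc(O)c2c(c1)O[C@H](c1ccc(OCc3ccccc3)c(OCc3ccccc3)c1)[C@@H](O)C2=O | intermediate
3 | (2R,3R)-7-benzyloxy-2-[3,4-bis(benzyloxy)phenyl]-3-hydroxy-4-oxochroman-5-yl trifluoromethanesulfonate | O(Cc1ccccc1)c1cc(OS(=O)(=O)C(F)(F)F)c2c(c1)O[C@H](c1ccc(OCc3ccccc3)c(OCc3ccccc3)c1)[C@@H](O)C2=O | intermediate
4 | (2R,3R)-7-benzyloxy-2-[3,4-bis(benzyloxy)phenyl]-3-hydroxychroman-4-one | O(Cc1ccccc1)c1ccc2c(c1)O[C@H](c1ccc(OCc3ccccc3)c(OCc3ccccc3)c1)[C@@H](O)C2=O | intermediate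
5 | (2R,3S,4R)-7-benzyloxy-2-[3,4-bis(benzyloxy)phenyl]chroman-3,4-diol (major 3,4-trans epimer) | O(Cc1ccccc1)c1ccc2c(c1)O[C@H](c1ccc(OCc3ccccc3)c(OCc3ccccc3)c1)[C@@H](O)[C@@H]2O | intermediate
6 | (2R,3S)-7-benzyloxy-2-[3,4-bis(benzyloxy)phenyl]chroman-3-ol | O(Cc1ccccc1)c1ccc2c(c1)O[C@H](c1ccc(OCc3ccccc3)c(OCc3ccccc3)c1)[C@@H](O)C2 | intermediate
7 | (2R,3S)-3,7-bis(benzyloxy)-2-[3,4-bis(benzyloxy)phenyl]chroman | O(Cc1ccccc1)c1ccc2c(c1)O[C@H](c1ccc(OCc3ccccc3)c(OCc3ccccc3)c1)[C@@H](OCc3ccccc3)C2 | intermediate
8 | (2R,3S)-3,7-bis(benzyloxy)-2-[3,4-bis(benzyloxy)phenyl]-6-bromochroman | O(Cc1ccccc1)c1c(Br)cc2c(c1)O[C@H](c1ccc(OCc3ccccc3)c(OCc3ccccc3)c1)[C@@H](OCc3ccccc3)C2 | intermediate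
9 | 2,4-dihydroxybenzaldehyde | O=Cc1ccc(O)cc1O | starting material
10 | 4-(benzyloxy)-2-hydroxybenzaldehyde | O=Cc1ccc(OCc2ccccc2)cc1O | intermediate
11 | {(2R,3S)-3,7-bis(benzyloxy)-2-[3,4-bis(benzyloxy)phenyl]chroman-6-yl}lithium | [Li]c1cc2c(cc1OCc3ccccc3)O[C@H](c1ccc(OCc3ccccc3)c(OCc3ccccc3)c1)[C@@H](OCc3ccccc3)C2 | intermediate
12 | sodium 5-(benzyloxy)-2-formylphenolate | [Na+].[O-]c1cc(OCc2ccccc2)ccc1C=O | intermediate
13 | (4-benzyloxy-2-hydroxyphenyl){(2R,3S)-3,7-bis(benzyloxy)-2-[3,4-bis(benzyloxy)phenyl]chroman-6-yl}methanol, carbinol epimers | OC(c1ccc(OCc3ccccc3)cc1O)c1cc2c(cc1OCc3ccccc3)O[C@H](c1ccc(OCc3ccccc3)c(OCc3ccccc3)c1)[C@@H](OCc3ccccc3)C2 | intermediate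
14 | 3,4-bis(benzyloxy)benzaldehyde | O=Cc1ccc(OCc2ccccc2)c(OCc2ccccc2)c1 | starting material
15 | (E)-2-{2-[3,4-bis(benzyloxy)phenyl]ethenyl}-4,4,5,5-tetramethyl-1,3,2-dioxaborolane | CC1(C)OB(OC1(C)C)/C=C/c1ccc(OCc3ccccc3)c(OCc3ccccc3)c1 | intermediate
16 | (E)-3-benzyloxy-6-(arylmethylidene)cyclohexa-2,4-dien-1-one, aryl = protected lower flavan-6-yl, ring D anti to the carbonyl | O=C1C=C(OCc3ccccc3)C=C/C1=C\c1cc2c(cc1OCc3ccccc3)O[C@H](c1ccc(OCc3ccccc3)c(OCc3ccccc3)c1)[C@@H](OCc3ccccc3)C2 | intermediate
17 | hepta-O-benzyl-3-deoxy-3β-(pinacolboryl) derivative of the target | O(Cc3ccccc3)c1ccc2c(c1)O[C@H](c1ccc(OCc3ccccc3)c(OCc3ccccc3)c1)[C@@H](B4OC(C)(C)C(C)(C)O4)[C@@H]2c1cc2c(cc1OCc3ccccc3)O[C@H](c1ccc(OCc3ccccc3)c(OCc3ccccc3)c1)[C@@H](OCc3ccccc3)C2 | intermediate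
18 | hepta-O-benzyl derivative of the target, upper 3β-OH free | O(Cc3ccccc3)c1ccc2c(c1)O[C@H](c1ccc(OCc3ccccc3)c(OCc3ccccc3)c1)[C@@H](O)[C@@H]2c1cc2c(cc1OCc3ccccc3)O[C@H](c1ccc(OCc3ccccc3)c(OCc3ccccc3)c1)[C@@H](OCc3ccccc3)C2 | intermediate
19 | target, upper (2R,3S,4R), lower (2R,3S) | Oc1ccc2c(c1)O[C@H](c1ccc(O)c(O)c1)[C@@H](O)[C@@H]2c1cc2c(cc1O)O[C@H](c1ccc(O)c(O)c1)[C@@H](O)C2 | target

Total step count: 13. Longest linear sequence: 11 steps (steps 1–7, 9, 11, 12, 13, from taxifolin).

Steps most likely to fail

Step 11. Three things may go wrong: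
- The cation developing at C2 may shed boron (ipso-substitution and ring opening) before O1 closes.
- The heavily stabilised methide may react too slowly and oligomerise through C8 of ring D.
- The acid may discriminate the two methide faces poorly.

The fallback gives up the cycloaddition for the known Lewis acid condensation of a flavan-3,4-diol with a flavan. It sets out from diol 5 and ether 7, both already in hand. TiCl4 in CH2Cl2 at 0 °C ionises the 4-hydroxyl of 5. The C4 cation is taken up by C6 of ring D of 7, which is used in about fourfold excess to outrun self-condensation of 5, the surplus being recovered. Attack from the face opposite to the 3-hydroxyl gives the 3,4-trans (4α) link. The path comes back to the route at 18, steps 7 to 12 fall away, and no compound outside the list is made (entry F0).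

Step 2. The chelated 5-hydroxyl may react too slowly with the mild imide while the base slowly opens or epimerises ring F. A stronger sulfonylating agent would attack the 3-hydroxyl. The fallback changes the order of protection and sets out from 2.
- The 3-hydroxyl is benzylated first under acid (benzyl 2,2,2-trichloroacetimidate, cat. TfOH, CH2Cl2/cyclohexane, 0 °C) to give (2R,3R)-3,7-bis(benzyloxy)-2-[3,4-bis(benzyloxy)phenyl]-5-hydroxychroman-4-one F1.
- With no other hydroxyl left, Tf2O/pyridine gives the 5-triflate of that ketone F2.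
- Formate reduction as in step 3 gives (2R,3R)-3,7-bis(benzyloxy)-2-[3,4-bis(benzyloxy)phenyl]chroman-4-one F3.
- NaBH4 gives (2R,3S,4R)-3,7-bis(benzyloxy)-2-[3,4-bis(benzyloxy)phenyl]chroman-4-ol F4.
- Et3SiH/TFA brings the path back to the route at 7, replacing steps 2 to 6.

Step 9. Addition to the electron-rich, poorly soluble phenolate-aldehyde may be slow. On warming, the aryllithium could then decay by proton transfer from its ortho benzyloxy methylene. The fallback uses a protected, fully electrophilic aldehyde and sets out from 10 and 8.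
- Allyl bromide/K2CO3/DMF converts 10 into 2-(allyloxy)-4-(benzyloxy)benzaldehyde F5.
- F5 takes up aryllithium 11 at −78 °C to give the 2-O-allyl ether of the benzhydrol F6.
- Pd(PPh3)4 (cat.) and morpholine in THF at rt remove the allyl group under neutral conditions that do not ionise the carbinol, and the path comes back to the route at 13.

Further compounds
F0 | step 11 | none | none
F1 | step 2 | (2R,3R)-3,7-bis(benzyloxy)-2-[3,4-bis(benzyloxy)phenyl]-5-hydroxychroman-4-one | O(Cc1ccccc1)c1cc(O)c2c(c1)O[C@H](c1ccc(OCc3ccccc3)c(OCc3ccccc3)c1)[C@@H](OCc3ccccc3)C2=O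
F2 | step 2 | (2R,3R)-3,7-bis(benzyloxy)-2-[3,4-bis(benzyloxy)phenyl]-4-oxochroman-5-yl trifluoromethanesulfonate | O(Cc1ccccc1)c1cc(OS(=O)(=O)C(F)(F)F)c2c(c1)O[C@H](c1ccc(OCc3ccccc3)c(OCc3ccccc3)c1)[C@@H](OCc3ccccc3)C2=O
F3 | step 2 | (2R,3R)-3,7-bis(benzyloxy)-2-[3,4-bis(benzyloxy)phenyl]chroman-4-one | O(Cc1ccccc1)c1ccc2c(c1)O[C@H](c1ccc(OCc3ccccc3)c(OCc3ccccc3)c1)[C@@H](OCc3ccccc3)C2=O
F4 | step 2 | (2R,3S,4R)-3,7-bis(benzyloxy)-2-[3,4-bis(benzyloxy)phenyl]chroman-4-ol | O(Cc1ccccc1)c1ccc2c(c1)O[C@H](c1ccc(OCc3ccccc3)c(OCc3ccccc3)c1)[C@@H](OCc3ccccc3)[C@@H]2O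
F5 | step 9 | 2-(allyloxy)-4-(benzyloxy)benzaldehyde | O=Cc1ccc(OCc2ccccc2)cc1OCC=C
F6 | step 9 | (2-allyloxy-4-benzyloxyphenyl){(2R,3S)-3,7-bis(benzyloxy)-2-[3,4-bis(benzyloxy)phenyl]chroman-6-yl}methanol, carbinol epimers | OC(c1ccc(OCc3ccccc3)cc1OCC=C)c1cc2c(cc1OCc3ccccc3)O[C@H](c1ccc(OCc3ccccc3)c(OCc3ccccc3)c1)[C@@H](OCc3ccccc3)C2
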